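**Strategy.** Both piperidine rings (N5, C6–C9, C9a of each quinolizidinone) are traced back to cyclopent-2-enone. The key step, a double Beckmann rearrangement, inserts nitrogen between C6 and C9a of two cyclopentanones. It exploits that C9a is the α-carbon and C9 the β-carbon of a cyclopentanone, so the C9/C9a relationship is set beforehand: trans (unit A) by conjugate addition–allylation, cis (unit B) by a Diels–Alder reaction whose temporary cyclohexene ring also delivers C1. The precursor is the bis-oxime of a 2-allyl-3-alkylcyclopentanone tethered to a cis-hydrindenone. Ozonolysis, Grignard addition and oxidation/aza-Michael cyclization then build both ketone rings, and an aldol condensation closes the macrocycle.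

Key step: step 6

Remark on the chemistry: locants are those of quinolizidin-2-one in each half (N5, C1–C4, C6–C9, C9a); unit A is the half with H-9/H-9a trans, unit B the half with H-9/H-9a cis; C1′–C5′ is the chain from C9 of unit B to C1 of unit A. C1 and C3, α to the ketones, are assumed to settle under mild base in the configuration of the target (equatorial methyl, no C1/C9 peri strain).

**Step 1**
Reactants: 1 7-bromohept-1-ene; 2 but-3-en-2-one
Product: 3 (E)-9-bromonon-3-en-2-one
Conditions: 2 (3 equiv), second-generation Hoveyda–Grubbs catalyst (2 mol %), CH2Cl2, 40 °C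
Reagents that add atoms: none
Why: Olefin cross-metathesis of a terminal alkene with an electron-poor vinyl ketone, which does not homodimerize readily, should give the (E)-enone selectively.

**Step 2**
Reactants: 3
Product: 4 {[(3E)-9-bromonona-1,3-dien-2-yl]oxy}triisopropylsilane
Conditions: TIPSOTf, Et3N, CH2Cl2, 0 °C
Reagents that add atoms: triisopropylsilyl trifluoromethanesulfonate, CC(C)[Si](C(C)C)(C(C)C)OS(=O)(=O)C(F)(F)F
Why: Soft enolization of the methyl ketone (silyl dienol ether formation) should give the cross-conjugated 2-silyloxydiene with the (E)-alkene intact, and the bulky silyl group makes it stable to the organometallic and basic steps that follow.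

**Step 3**
Reactants: 4; 5 cyclopent-2-en-1-one; 6 allyl iodide
Product: 9 (2S,3R)-2-allyl-3-[(6E)-8-(triisopropylsilyloxy)nona-6,8-dien-1-yl]cyclopentan-1-one, via Grignard reagent 7 (not isolated), via magnesium enolate 8 (not isolated)
Conditions: Mg, Et2O; then 5, CuBr·SMe2 (5 mol %), (R)-1-[(SP)-2-(diphenylphosphino)ferrocenyl]ethyldicyclohexylphosphine (6 mol %; the mirror-image ligand if the sense of induction requires it), t-BuOMe, −78 °C; then 6, DMPU, −78 → 0 °C
Reagents that add atoms: magnesium, [Mg] (present only in 7 and 8)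
Why: Copper-catalysed asymmetric conjugate addition of the Grignard reagent sets C9 of unit A under ligand control, and the regiospecific enolate is allylated anti to the new chain, so this three-component coupling should give the trans-2,3-disubstituted cyclopentanone.

**Step 4**
Reactants: 9; 5 cyclopent-2-en-1-one
Product: 10 (2S,3R)-2-allyl-3-{5-[(3aR,7S,7aR)-1-oxo-5-(triisopropylsilyloxy)-2,3,3a,4,7,7a-hexahydro-1H-inden-7-yl]pentyl}cyclopentan-1-one (all-cis H-3a/H-7/H-7a)
Conditions: 5 (3 equiv), (S)-3,3-diphenyl-1-(o-tolyl)tetrahydro-1H,3H-pyrrolo[1,2-c][1,3,2]oxazaborole activated with HNTf2 (20 mol %; the (R)-catalyst if the sense of induction requires it), CH2Cl2, −78 → −40 °C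
Reagents that add atoms: none
Why: Catalytic asymmetric Diels–Alder reaction in which the oxazaborolidinium ion activates only the enone and shields one face, the CH2 terminus of the diene bonds to the β-carbon and the diene adds endo, so C1, C9 and C9a of unit B are set in one event with the configuration of the target and the cis fusion is locked by the temporary cyclohexene ring.

**Step 5**
Reactants: 10
Product: 11 bis-(E)-oxime of 10 (each OH anti to the more substituted α-carbon)
Conditions: NH2OH·HCl, pyridine, EtOH, rt
Reagents that add atoms: hydroxylamine hydrochloride, NO.Cl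
Why: Oxime formation from both ketones should place each OH away from the substituted α-carbon (C9a of each unit), the geometry the rearrangement needs, and the basic medium spares the silyl enol ether.

**Step 6**
Reactants: 11
Product: 13 (5R,6S)-6-allyl-5-{5-[(4aR,8S,8aR)-2-oxo-6-(triisopropylsilyloxy)-1,2,3,4,4a,5,8,8a-octahydroquinolin-8-yl]pentyl}piperidin-2-one, via bis-tosylate 12 (not isolated)
Conditions: TsCl, aq. NaOH, THF, 0 °C; then 50 °C
Reagents that add atoms: p-toluenesulfonyl chloride, Cc1ccc(cc1)S(Cl)(=O)=O (tosyl groups of 12 only); water, O (lactam oxygens)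
Why: Double Beckmann rearrangement: each oxime is O-sulfonylated and ionizes with concerted 1,2-shift of the anti α-carbon from C6 to nitrogen, and water adds to the resulting imidoyl species to give the δ-lactam. The closest known reaction type is the Beckmann rearrangement of 2-substituted cyclopentanone and cis-hydrindanone oxime sulfonates to 6-substituted piperidin-2-ones and cis-octahydroquinolin-2-ones. No ring is closed anew; each cyclopentanone ring is enlarged to the six-membered ring N5–C6–C7–C8–C9–C9a by insertion of nitrogen between C6 and C9a. No new stereocentre is formed, because C9a migrates with retention, so the cis (unit B, held by the cyclohexene ring) and trans (unit A) C9/C9a relationships are carried over unchanged. The step needs migration of C9a rather than C7, which the (E)-oxime geometry secures, and survival of the silyl enol ether and the allyl group, which the basic aqueous medium allows.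

**Step 7**
Reactants: 13
Product: 15 2-[(2R,3R)-6-oxo-2-{(2R)-1-oxo-7-[(2S,3R)-6-oxo-2-(2-oxoethyl)piperidin-3-yl]heptan-2-yl}piperidin-3-yl]acetic acid, via silyl ester 14 (not isolated)
Conditions: O3, CH2Cl2, −78 °C; Me2S; then AcOH, THF–H2O, rt
Reagents that add atoms: ozone, [O-][O+]=O
Why: Ozonolysis cleaves the allyl group of unit A and the temporary cyclohexene of unit B, and because the enol-ether carbon emerges as a silyl ester (then the acid, C2′) while the two CH= carbons become the aldehydes that are C2 of each unit, the three termini are differentiated by oxidation level.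

**Step 8**
Reactants: 15; 16 isopropenylmagnesium bromide
Product: 17 bis(allylic alcohol) acid: 15 with each CHO converted into CH(OH)C(CH3)=CH2 (carbinol epimers, of no consequence)
Conditions: 16 (8 equiv), CeCl3, THF, −78 → 0 °C; aq. NH4Cl
Reagents that add atoms: none
Why: Cerium-modified Grignard addition should attack the two aldehydes without enolizing them while the carboxylate and the N-metallated lactams stay inert, and the new carbinol centres are oxidized away in step 10.

**Step 9**
Reactants: 17
Product: 18 diamino triol: both lactam C=O reduced to CH2 and CO2H to CH2OH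
Conditions: LiAlH4, THF, reflux
Reagents that add atoms: none
Why: Hydride reduction of secondary lactams and of the acid should give the two piperidines (C6 becomes CH2) and the primary alcohol, leaving the allylic alcohols and 1,1-disubstituted alkenes untouched.

**Step 10**
Reactants: 18
Product: 20 bis-quinolizidinone alcohol: unit A (C1 unsubstituted) joined from C9 by (CH2)5 to C1 of unit B, which carries CH2CH2OH at C9; stereocentres as in 28, via bis-enone 19 (not isolated)
Conditions: MnO2, CH2Cl2, rt; then Et3N, MeOH, rt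
Reagents that add atoms: none
Why: Allylic oxidation with MnO2 touches only the two allylic alcohols, and each isopropenyl ketone is trapped by its own secondary amine in a 6-endo-trig aza-Michael addition that closes the ketone ring, with C3 set by protonation and equilibrated to the equatorial methyl epimer while C1 of unit B keeps the stable orientation it received in step 4.

**Step 11**
Reactants: 20
Product: 21 aldehyde: 20 with CH2CHO at C9 of unit B
Conditions: (COCl)2, DMSO, CH2Cl2, −78 °C; Et3N
Reagents that add atoms: none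
Why: Swern oxidation should convert the remaining primary alcohol into the aldehyde in the presence of tertiary amines and ketones.

**Step 12**
Reactants: 21; 22 [2-(1,3-dioxolan-2-yl)ethyl]triphenylphosphonium bromide
Product: 24 (Z)-alkenyl dioxolane: C9 of unit B carries CH2CH=CHCH2CH(OCH2CH2O), via ylide 23 (not isolated)
Conditions: 22, KN(SiMe3)2, THF, −78 °C; then 21, −78 → 0 °C
Reagents that add atoms: none
Why: Wittig olefination with the non-stabilized ylide should take the unhindered aldehyde far faster than the two α,α′-disubstituted ketones at low temperature and adds C3′–C5′ with C5′ masked as a dioxolane.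

**Step 13**
Reactants: 24
Product: 25 saturated dioxolane: C9 of unit B carries (CH2)4CH(OCH2CH2O)
Conditions: H2 (1 atm), Pd/C, EtOAc, rt
Reagents that add atoms: none
Why: Catalytic hydrogenation saturates the alkene so that the aldehyde released next is not β,γ-unsaturated and cannot drift into conjugation, while ketones, amines and the acetal are inert.

**Step 14**
Reactants: 25
Product: 27 macrocyclic enone: 28 with an (E)-C1=C5′ double bond at C1 of unit A, via keto aldehyde 26 (not isolated)
Conditions: 1 M HCl, THF, rt; NaHCO3; then pyrrolidine, AcOH, toluene (1 mM), 4 Å sieves, 50 °C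
Reagents that add atoms: water, O (oxygen of 26 only)
Why: Acetal hydrolysis followed by amine-catalysed intramolecular aldol condensation should close the sixteen-membered ring, because C1 of unit A is the only α-carbon in the molecule with two hydrogens and so the only site where aldol addition can be followed by dehydration to an α-alkylidene ketone, with high dilution suppressing intermolecular condensation.

**Step 15**
Reactants: 27
Product: 28 target
Conditions: H2 (1 atm), Pd/C, EtOAc, rt; then Et3N, MeOH, rt
Reagents that add atoms: none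
Why: Catalytic hydrogenation of the exocyclic enone C=C completes the second pentamethylene chain, and the new centre C1 of unit A, α to the ketone, should equilibrate under mild base to the axial-chain epimer that avoids the peri interaction with the equatorial C9 chain, as in the target.

**Compound list**

1 | 7-bromohept-1-ene | C=CCCCCCBr | starting material
2 | but-3-en-2-one | CC(=O)C=C | starting material
3 | (E)-9-bromonon-3-en-2-one | CC(=O)/C=C/CCCCCBr | intermediate
4 | {[(3E)-9-bromonona-1,3-dien-2-yl]oxy}triisopropylsilane | C=C(O[Si](C(C)C)(C(C)C)C(C)C)/C=C/CCCCCBr | intermediate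
5 | cyclopent-2-en-1-one | O=C1C=CCC1 | starting material
6 | allyl iodide (3-iodoprop-1-ene) | C=CCI | starting material
7 | [(6E)-8-(triisopropylsilyloxy)nona-6,8-dien-1-yl]magnesium bromide | C=C(O[Si](C(C)C)(C(C)C)C(C)C)/C=C/CCCCC[Mg]Br | intermediate
8 | bromomagnesium (3R)-3-[(6E)-8-(triisopropylsilyloxy)nona-6,8-dien-1-yl]cyclopent-1-en-1-olate | Br[Mg]OC1=C[C@H](CCCCC/C=C/C(=C)O[Si](C(C)C)(C(C)C)C(C)C)CC1 | intermediate
9 | (2S,3R)-2-allyl-3-[(6E)-8-(triisopropylsilyloxy)nona-6,8-dien-1-yl]cyclopentan-1-one | O=C1CC[C@@H](CCCCC/C=C/C(=C)O[Si](C(C)C)(C(C)C)C(C)C)[C@@H]1CC=C | intermediate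
10 | (2S,3R)-2-allyl-3-{5-[(3aR,7S,7aR)-1-oxo-5-(triisopropylsilyloxy)-2,3,3a,4,7,7a-hexahydro-1H-inden-7-yl]pentyl}cyclopentan-1-one | O=C1CC[C@@H](CCCCC[C@H]2C=C(O[Si](C(C)C)(C(C)C)C(C)C)C[C@H]3CCC(=O)[C@@H]23)[C@@H]1CC=C | intermediate
11 | bis-(E)-oxime of 10 | O/N=C1\CC[C@@H](CCCCC[C@H]2C=C(O[Si](C(C)C)(C(C)C)C(C)C)C[C@H]3CC/C(=N\O)[C@@H]23)[C@@H]1CC=C | intermediate
12 | bis(O-tosyl oxime) of 10 | Cc1ccc(cc1)S(=O)(=O)O/N=C1\CC[C@@H](CCCCC[C@H]2C=C(O[Si](C(C)C)(C(C)C)C(C)C)C[C@H]3CC/C(=N\OS(=O)(=O)c4ccc(C)cc4)[C@@H]23)[C@@H]1CC=C | intermediate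
13 | (5R,6S)-6-allyl-5-{5-[(4aR,8S,8aR)-2-oxo-6-(triisopropylsilyloxy)-1,2,3,4,4a,5,8,8a-octahydroquinolin-8-yl]pentyl}piperidin-2-one | O=C1CC[C@@H](CCCCC[C@H]2C=C(O[Si](C(C)C)(C(C)C)C(C)C)C[C@H]3CCC(=O)N[C@@H]23)[C@H](CC=C)N1 | intermediate
14 | triisopropylsilyl ester of 15 | O=C1CC[C@@H](CCCCC[C@@H](C=O)[C@@H]2NC(=O)CC[C@@H]2CC(=O)O[Si](C(C)C)(C(C)C)C(C)C)[C@H](CC=O)N1 | intermediate
15 | 2-[(2R,3R)-6-oxo-2-{(2R)-1-oxo-7-[(2S,3R)-6-oxo-2-(2-oxoethyl)piperidin-3-yl]heptan-2-yl}piperidin-3-yl]acetic acid | O=C1CC[C@@H](CCCCC[C@@H](C=O)[C@@H]2NC(=O)CC[C@@H]2CC(O)=O)[C@H](CC=O)N1 | intermediate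
16 | isopropenylmagnesium bromide | CC(=C)[Mg]Br | starting material
17 | bis(allylic alcohol) acid (15 with each CHO as CH(OH)C(CH3)=CH2; carbinol epimers) | O=C1CC[C@@H](CCCCC[C@@H](C(O)C(C)=C)[C@@H]2NC(=O)CC[C@@H]2CC(O)=O)[C@H](CC(O)C(C)=C)N1 | intermediate
18 | diamino triol (two piperidines, two allylic alcohols, one primary alcohol) | C1CC[C@@H](CCCCC[C@@H](C(O)C(C)=C)[C@@H]2NCCC[C@@H]2CCO)[C@H](CC(O)C(C)=C)N1 | intermediate
19 | bis(amino isopropenyl ketone) | C1CC[C@@H](CCCCC[C@@H](C(=O)C(C)=C)[C@@H]2NCCC[C@@H]2CCO)[C@H](CC(=O)C(C)=C)N1 | intermediate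
20 | bis-quinolizidinone alcohol (unit A linked C9–(CH2)5–C1 to unit B bearing 9-(2-hydroxyethyl); stereocentres as in 28) | C[C@H]1CN2CCC[C@@H](CCCCC[C@H]3C(=O)[C@@H](C)CN4CCC[C@H](CCO)[C@H]34)[C@@H]2CC1=O | intermediate
21 | bis-quinolizidinone aldehyde (9-(2-oxoethyl) on unit B) | C[C@H]1CN2CCC[C@@H](CCCCC[C@H]3C(=O)[C@@H](C)CN4CCC[C@H](CC=O)[C@H]34)[C@@H]2CC1=O | intermediate
22 | [2-(1,3-dioxolan-2-yl)ethyl]triphenylphosphonium bromide | [Br-].C1COC(CC[P+](c2ccccc2)(c2ccccc2)c2ccccc2)O1 | starting material
23 | [3-(1,3-dioxolan-2-yl)propylidene]... ylide of 22, 2-(1,3-dioxolan-2-yl)ethylidene(triphenyl)phosphorane | C1COC(CC=P(c2ccccc2)(c2ccccc2)c2ccccc2)O1 | intermediate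
24 | (Z)-alkenyl dioxolane (unit B C9 chain CH2CH=CHCH2CH(OCH2CH2O)) | C[C@H]1CN2CCC[C@@H](CCCCC[C@H]3C(=O)[C@@H](C)CN4CCC[C@H](C/C=C\CC5OCCO5)[C@H]34)[C@@H]2CC1=O | intermediate
25 | saturated dioxolane (unit B C9 chain (CH2)4CH(OCH2CH2O)) | C[C@H]1CN2CCC[C@@H](CCCCC[C@H]3C(=O)[C@@H](C)CN4CCC[C@H](CCCCC5OCCO5)[C@H]34)[C@@H]2CC1=O | intermediate
26 | keto aldehyde (unit B C9 chain (CH2)4CHO) | C[C@H]1CN2CCC[C@@H](CCCCC[C@H]3C(=O)[C@@H](C)CN4CCC[C@H](CCCCC=O)[C@H]34)[C@@H]2CC1=O | intermediate
27 | macrocyclic enone (28 with (E)-C1=C5′ at unit A) | C[C@H]1CN2CCC[C@H]3CCCCC[C@H]4C(=O)[C@@H](C)CN5CCC[C@H](CCCC/C=C(/C1=O)[C@@H]32)[C@H]45 | intermediate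
28 | target bis-quinolizidinone macrocycle (unit A 1S,3S,9R,9aR; unit B 1R,3S,9S,9aR) | C[C@H]1CN2CCC[C@H]3CCCCC[C@H]4C(=O)[C@@H](C)CN5CCC[C@H](CCCCC[C@H](C1=O)[C@@H]32)[C@H]45 | target

**Total step count:** 15. **Longest linear sequence:** 15 steps (1 → 28).

**Steps most likely to fail**

Step 14 (macrocyclizing aldol condensation). Intermolecular aldol oligomerization may outrun the slow sixteen-membered ring closure, and enamine-mediated β-elimination could scramble C9a of unit B. The fallback sets out from 25 and returns at 27. Acetal hydrolysis gives keto aldehyde 26, now isolated, and Ph3P=CH2 converts it into the terminal alkene F1. α-Methylenation of the only methylene ketone (paraformaldehyde, N-methylanilinium trifluoroacetate, THF, reflux) gives the exo-methylene ketone F2. Ring-closing metathesis of its bis-ammonium tosylate with second-generation Hoveyda–Grubbs catalyst forms the same C1=C5′ bond and gives 27.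

Step 10 (oxidation and double aza-Michael closure). MnO2 may also oxidize the secondary amines or stall, and amine and enone of different molecules may combine. The fallback sets out from 18 and returns at 21. Boc2O gives the bis-carbamate F3, and Dess–Martin periodinane oxidizes all three alcohols to the bis-enone aldehyde F4. CF3CO2H removes both carbamates, and neutralization with NaHCO3 lets the freed amines close both rings by aza-Michael addition, giving aldehyde 21 directly.

Step 3 (asymmetric conjugate addition and allylation). Enantioselectivity on the five-membered enone may be insufficient and allylation of the magnesium enolate incomplete. The fallback sets out from 4 and returns at 9. Grignard reagent 7 is added to 3-ethoxycyclopent-2-en-1-one and mild acid work-up (aqueous oxalic acid) gives the 3-substituted cyclopentenone F5. Asymmetric conjugate reduction with a copper hydride catalyst (CuCl, NaOt-Bu, (R)-p-tol-BINAP, Ph2SiH2) sets C9 and leaves the silyl enol ether F6. This is allylated with 6 and tetrabutylammonium difluorotriphenylsilicate anti to the side chain to give 9.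

**Further compounds**

F1 | step 14 | keto alkene (unit B C9 chain hex-5-enyl) | C[C@H]1CN2CCC[C@@H](CCCCC[C@H]3C(=O)[C@@H](C)CN4CCC[C@H](CCCCC=C)[C@H]34)[C@@H]2CC1=O
F2 | step 14 | exo-methylene ketone (F1 with C1 of unit A as C=CH2) | C[C@H]1CN2CCC[C@@H](CCCCC[C@H]3C(=O)[C@@H](C)CN4CCC[C@H](CCCCC=C)[C@H]34)[C@@H]2C(=C)C1=O
F3 | step 10 | bis(N-tert-butoxycarbonyl) derivative of 18 | C1CC[C@@H](CCCCC[C@@H](C(O)C(C)=C)[C@@H]2N(C(=O)OC(C)(C)C)CCC[C@@H]2CCO)[C@H](CC(O)C(C)=C)N1C(=O)OC(C)(C)C
F4 | step 10 | bis(N-tert-butoxycarbonyl) bis-enone aldehyde | C1CC[C@@H](CCCCC[C@@H](C(=O)C(C)=C)[C@@H]2N(C(=O)OC(C)(C)C)CCC[C@@H]2CC=O)[C@H](CC(=O)C(C)=C)N1C(=O)OC(C)(C)C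
F5 | step 3 | 3-[(6E)-8-(triisopropylsilyloxy)nona-6,8-dien-1-yl]cyclopent-2-en-1-one | O=C1C=C(CCCCC/C=C/C(=C)O[Si](C(C)C)(C(C)C)C(C)C)CC1
F6 | step 3 | diphenylsilyl enol ether of (3R)-3-[(6E)-8-(triisopropylsilyloxy)nona-6,8-dien-1-yl]cyclopentanone | [SiH](c1ccccc1)(c1ccccc1)OC1=C[C@H](CCCCC/C=C/C(=C)O[Si](C(C)C)(C(C)C)C(C)C)CC1
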